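The route rests on cutting the C2=C3 double bond of the cyclopentene (ring B), the only alkene of the target, which lies between the methyl-bearing ring-fusion carbon C1 and the isopropyl carbinol carbon C4 of the trans-fused bicyclo[5.3.0]decene. Both alkene carbons arrive as terminal vinyl groups in one three-component coupling on a cycloheptenone (ring A): vinyl adds to C1 and acrolein is trapped at C5. Ring-closing metathesis then joins C2 to C3 and creates the rigid hydroazulene whose faces steer the later isopropyl addition at C4 and hydride delivery at C6. The metathesis precursor is a 2-(1-hydroxyallyl)-3-vinylcycloheptanone already carrying the C8 carbinol, set by desymmetrising a meso oxabicyclic ketone.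

Key step: step 6

Numbering: C1 = ring-fusion carbon bearing CH3; C2=C3 = alkene of ring B; C4 = carbinol carbon bearing isopropyl; C5 = ring-fusion CH; C6 = ester carbinol; C7 = CH2; C8 = C(CH3)(OH); C9 and C10 = CH2 back to C1; ring A = C1, C5–C10; ring B = C1–C5; names of bicyclo[5.3.0] compounds use these route locants; β = face of the C1 methyl, α = face of H5.

Assumption: the sense of induction of the chiral lithium amide (step 3) and of the chiral copper catalyst (step 5) is assigned by analogy with simpler ketones and enones, and the antipodal amine or ligand would be used if either proves opposite; C4 (compounds 12–15) and C6 (compounds 15, 16, 18) are carried as epimer mixtures because both centres are reset later.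

Step 1
Reactants: 1 2,5-dimethylfuran; 2 1,1,3-trichloropropan-2-one
Product: 4 (1R,5S)-1,5-dimethyl-8-oxabicyclo[3.2.1]oct-6-en-3-one (meso), via dichloro cycloadduct 3 (not isolated)
Conditions: Et3N, CF3CH2OH, 0 °C to rt; crude 3 then Zn–Cu couple, NH4Cl, MeOH, rt
Reagents that add atoms: none
Why: Oxyallyl-cation [4+3] cycloaddition: base-induced loss of HCl from 2 in the ionising fluorinated alcohol gives a 1,3-dichloro-oxyallyl cation that adds across the electron-rich furan diene, and Zn–Cu reductive dechlorination of crude 3 leaves the ketone; the oxygen bridge forces the two methyl-bearing bridgeheads cis, so a single meso compound results.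

Step 2
Reactants: 4
Product: 5 (1R,5S)-1,5-dimethyl-8-oxabicyclo[3.2.1]octan-3-one (meso)
Conditions: H2 (1 atm), Pd/C, EtOAc, rt
Reagents that add atoms: none
Why: Catalytic hydrogenation saturates the strained cis-alkene without touching the ketone or the ether bridge, so that the enone of step 4 is not a dienone open to 1,6-addition; no stereocentre changes.

Step 3
Reactants: 5
Product: 7 (1S,5R)-1,5-dimethyl-3-(trimethylsilyloxy)-8-oxabicyclo[3.2.1]oct-2-ene, via lithium enolate 6 (not isolated)
Conditions: lithium bis[(S)-1-phenylethyl]amide (from the amine and n-BuLi), LiCl, TMSCl (in situ quench), THF, −100 °C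
Reagents that add atoms: chlorotrimethylsilane, C[Si](C)(C)Cl
Why: Enantiotopic-group-selective deprotonation of a meso ketone by a chiral lithium amide with in situ silylation (asymmetric desymmetrisation): the base removes one of the two enantiotopic α-CH2 hydrogens, which decides which bridgehead becomes C8 and so fixes the absolute configuration (R) of the future C8 carbinol.

Step 4
Reactants: 7
Product: 8 (R)-3,6-dimethyl-6-(trimethylsilyloxy)cyclohept-2-en-1-one
Conditions: TMSOTf (0.1 equiv), CH2Cl2, −78 °C; Et3N quench
Reagents that add atoms: none
Why: Lewis-acid-induced vinylogous β-elimination of a β-alkoxy silyl enol ether: silylation of the bridging oxygen lets the enol ether push out the allylic C1–O bond, giving the enone and leaving the silyl group on the C8 oxygen; the C8–O bond is not broken, so its configuration is kept.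

Step 5
Reactants: 8; 9 vinylmagnesium bromide; 10 acrolein
Product: 13 (2R,3S,6R)-3-ethenyl-6-hydroxy-2-(1-hydroxyprop-2-en-1-yl)-3,6-dimethylcycloheptan-1-one (carbinol epimers), via magnesium enolate 11 (not isolated), via silyl-protected aldol 12 (not isolated)
Conditions: 9, Cu(OTf)2 (5 mol %), (S)-1-(1-hydroxy-4-methylpentan-2-yl)-3-mesitylimidazolinium hexafluorophosphate (6 mol %), Et2O, −30 °C; then 10, −78 °C; aq NH4Cl; citric acid, MeOH, 0 °C
Reagents that add atoms: none
Why: Copper-catalysed asymmetric conjugate addition of a Grignard reagent to a β-methyl cycloalkenone with aldol trapping of the magnesium enolate (three-component coupling): the chiral NHC–copper catalyst should set the quaternary centre C1 under catalyst control with vinyl on the α face (the 1,4-remote C8 centre is expected to exert little bias and its silyl ether blocks alkoxide-directed delivery), acrolein should add to C5 through a Zimmerman–Traxler transition state anti to the pseudo-axial vinyl group so that the side chain is trans to it, the carbinol centre C4 is left uncontrolled because step 8 erases it, and the acidic methanol work-up cleaves the tertiary TMS ether.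

Step 6
Reactants: 13
Product: 14 (1S,5R,8R)-4,8-dihydroxy-1,8-dimethylbicyclo[5.3.0]dec-2-en-6-one (route locants; trans-fused; both C4 epimers)
Conditions: second-generation Grubbs catalyst RuCl2(H2IMes)(PCy3)(=CHPh) (5 mol %), CH2Cl2 (0.005 M), 40 °C
Reagents that add atoms: none
Why: Ring-closing olefin metathesis: the ruthenium alkylidene loads on the unhindered vinyl group of the allylic alcohol, [2+2] cycloaddition with the neopentyl vinyl group on C1 and cycloreversion of the ruthenacyclobutane release ethylene and join C2 to C3. The closest known reaction type is cyclopentene formation from 1,6-dienes whose vinyl groups sit on carbinol and quaternary carbons. Ring B is closed as a five-membered ring in the ring-closing-metathesis mode, trans-fused onto the seven-membered ring A. No stereocentre is created: the cis alkene geometry is imposed by the ring, and the trans fusion is inherited from the trans arrangement of vinyl group and side chain set in step 5. The step needs cyclisation to outrun cross-metathesis and alkene migration; this is secured because the two vinyl groups sit on adjacent ring atoms and can only form a five-membered ring, the alkene has no allylic hydrogen on its C1 side, and high dilution suppresses dimers.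

Step 7
Reactants: 14
Product: 15 (1S,5S,8R)-1,8-dimethylbicyclo[5.3.0]dec-2-ene-4,6,8-triol (route locants; C4 and C6 epimers)
Conditions: NaBH4, MeOH, 0 °C
Reagents that add atoms: none
Why: Borohydride reduction of the saturated ketone only masks C6 as an alcohol during steps 8 and 9, so its facial outcome (attack anti to the angular methyl, giving mainly the alcohol cis to it, is expected) does not matter.

Step 8
Reactants: 15
Product: 16 (1S,5S,8R)-6,8-dihydroxy-1,8-dimethylbicyclo[5.3.0]dec-2-en-4-one (route locants; C6 epimers)
Conditions: activated MnO2 (excess), CH2Cl2, rt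
Reagents that add atoms: none
Why: Chemoselective MnO2 oxidation of the allylic C4 alcohol (both epimers converge on one cyclopentenone) leaves the saturated secondary C6 alcohol and the tertiary C8 alcohol untouched.

Step 9
Reactants: 16; 17 isopropylmagnesium chloride
Product: 18 (1S,4S,5S,8R)-4-isopropyl-1,8-dimethylbicyclo[5.3.0]dec-2-ene-4,6,8-triol (route locants; C6 epimers)
Conditions: 17 (5 equiv) premixed with anhydrous CeCl3 (5 equiv), THF, −78 °C to −40 °C; aq NH4Cl
Reagents that add atoms: none
Why: Organocerium 1,2-addition to a hindered, enolisable enone (cerium suppresses enolisation, β-hydride reduction and conjugate addition, and the two hydroxyls are carried as alkoxides); the nucleophile should enter the cyclopentenone on the α face, anti to the adjacent C5–C6 bond and to the angular C1 methyl, which places the C4 hydroxyl β as required.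

Step 10
Reactants: 18
Product: 19 (1S,4S,5R,8R)-4,8-dihydroxy-4-isopropyl-1,8-dimethylbicyclo[5.3.0]dec-2-en-6-one (route locants)
Conditions: Dess–Martin periodinane, NaHCO3, CH2Cl2, 0 °C to rt; used crude
Reagents that add atoms: none
Why: Dess–Martin oxidation of the only secondary alcohol regenerates the C6 ketone under buffered, non-basic conditions that avoid retro-aldol cleavage of the two β-hydroxy ketone units, and both C6 epimers converge; tertiary alcohols are inert.

Step 11
Reactants: 19
Product: 20 (1S,4S,5S,6S,8R)-4-isopropyl-1,8-dimethylbicyclo[5.3.0]dec-2-ene-4,6,8-triol (route locants)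
Conditions: Me4NBH(OAc)3, MeCN/AcOH (1:1), −30 °C to −20 °C
Reagents that add atoms: none
Why: Evans–Saksena hydroxyl-directed reduction: the triacetoxyborohydride exchanges onto the β-hydroxyls at C4 and C8, which both lie on the β face, and delivers hydride intramolecularly to that face of C6, so the new hydroxyl is α and 1,3-anti to both, as in the target.

Step 12
Reactants: 20; 21 4-acetoxy-3-methoxybenzoic acid
Product: 23 (1S,4S,5S,6S,8R)-4,8-dihydroxy-4-isopropyl-1,8-dimethylbicyclo[5.3.0]dec-2-en-6-yl 4-hydroxy-3-methoxybenzoate (route locants), via aryl acetate 22 (not isolated)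
Conditions: 21, EDC·HCl, DMAP, CH2Cl2, rt; then pyrrolidine, 0 °C
Reagents that add atoms: none
Why: Steglich esterification should acylate the lone secondary hydroxyl in preference to the two tertiary ones, and aminolysis by pyrrolidine cleaves the phenolic acetate much faster than the hindered benzoate of a secondary alcohol, so the vanillate is unveiled in the same flask.

Compound list
1 | 2,5-dimethylfuran | Cc1ccc(C)o1 | starting material
2 | 1,1,3-trichloropropan-2-one | O=C(CCl)C(Cl)Cl | starting material
3 | 2,4-dichloro-1,5-dimethyl-8-oxabicyclo[3.2.1]oct-6-en-3-one (cis bridgeheads; C–Cl epimers) | C[C@]12C=C[C@](C)(O1)C(Cl)C(=O)C2Cl | intermediate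
4 | (1R,5S)-1,5-dimethyl-8-oxabicyclo[3.2.1]oct-6-en-3-one (meso) | C[C@]12C=C[C@](C)(O1)CC(=O)C2 | intermediate
5 | (1R,5S)-1,5-dimethyl-8-oxabicyclo[3.2.1]octan-3-one (meso) | C[C@]12CC[C@](C)(O1)CC(=O)C2 | intermediate
6 | lithium (1S,5R)-1,5-dimethyl-8-oxabicyclo[3.2.1]oct-2-en-3-olate | C[C@]12CC[C@](C)(O1)C=C(O[Li])C2 | intermediate
7 | (1S,5R)-1,5-dimethyl-3-(trimethylsilyloxy)-8-oxabicyclo[3.2.1]oct-2-ene | C[C@]12CC[C@](C)(O1)C=C(O[Si](C)(C)C)C2 | intermediate
8 | (R)-3,6-dimethyl-6-(trimethylsilyloxy)cyclohept-2-en-1-one | CC1=CC(=O)C[C@](C)(O[Si](C)(C)C)CC1 | intermediate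
9 | vinylmagnesium bromide | C=C[Mg]Br | starting material
10 | acrolein (prop-2-enal) | C=CC=O | starting material
11 | bromomagnesium (3S,6R)-3-ethenyl-3,6-dimethyl-6-(trimethylsilyloxy)cyclohept-1-en-1-olate | Br[Mg]OC1=C[C@](C)(C=C)CC[C@@](C)(O[Si](C)(C)C)C1 | intermediate
12 | (2R,3S,6R)-3-ethenyl-2-(1-hydroxyprop-2-en-1-yl)-3,6-dimethyl-6-(trimethylsilyloxy)cycloheptan-1-one (carbinol epimers) | O=C1C[C@](C)(O[Si](C)(C)C)CC[C@@](C)(C=C)[C@@H]1C(O)C=C | intermediate
13 | (2R,3S,6R)-3-ethenyl-6-hydroxy-2-(1-hydroxyprop-2-en-1-yl)-3,6-dimethylcycloheptan-1-one (carbinol epimers) | O=C1C[C@](C)(O)CC[C@@](C)(C=C)[C@@H]1C(O)C=C | intermediate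
14 | (1S,5R,8R)-4,8-dihydroxy-1,8-dimethylbicyclo[5.3.0]dec-2-en-6-one (route locants; trans-fused; C4 epimers) | O=C1C[C@](C)(O)CC[C@@]2(C)C=CC(O)[C@H]12 | intermediate
15 | (1S,5S,8R)-1,8-dimethylbicyclo[5.3.0]dec-2-ene-4,6,8-triol (route locants; C4 and C6 epimers) | OC1C[C@](C)(O)CC[C@@]2(C)C=CC(O)[C@H]12 | intermediate
16 | (1S,5S,8R)-6,8-dihydroxy-1,8-dimethylbicyclo[5.3.0]dec-2-en-4-one (route locants; C6 epimers) | OC1C[C@](C)(O)CC[C@@]2(C)C=CC(=O)[C@H]12 | intermediate
17 | isopropylmagnesium chloride | CC(C)[Mg]Cl | starting material
18 | (1S,4S,5S,8R)-4-isopropyl-1,8-dimethylbicyclo[5.3.0]dec-2-ene-4,6,8-triol (route locants; C6 epimers) | OC1C[C@](C)(O)CC[C@@]2(C)C=C[C@@](O)(C(C)C)[C@H]12 | intermediate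
19 | (1S,4S,5R,8R)-4,8-dihydroxy-4-isopropyl-1,8-dimethylbicyclo[5.3.0]dec-2-en-6-one (route locants) | O=C1C[C@](C)(O)CC[C@@]2(C)C=C[C@@](O)(C(C)C)[C@H]12 | intermediate
20 | (1S,4S,5S,6S,8R)-4-isopropyl-1,8-dimethylbicyclo[5.3.0]dec-2-ene-4,6,8-triol (route locants) | O[C@H]1C[C@](C)(O)CC[C@@]2(C)C=C[C@@](O)(C(C)C)[C@H]12 | intermediate
21 | 4-acetoxy-3-methoxybenzoic acid | COc1cc(C(=O)O)ccc1OC(C)=O | starting material
22 | (1S,4S,5S,6S,8R)-4,8-dihydroxy-4-isopropyl-1,8-dimethylbicyclo[5.3.0]dec-2-en-6-yl 4-acetoxy-3-methoxybenzoate (route locants) | COc1cc(C(=O)O[C@H]2C[C@](C)(O)CC[C@@]3(C)C=C[C@@](O)(C(C)C)[C@H]23)ccc1OC(C)=O | intermediate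
23 | (1S,4S,5S,6S,8R)-4,8-dihydroxy-4-isopropyl-1,8-dimethylbicyclo[5.3.0]dec-2-en-6-yl 4-hydroxy-3-methoxybenzoate (route locants) | COc1cc(C(=O)O[C@H]2C[C@](C)(O)CC[C@@]3(C)C=C[C@@](O)(C(C)C)[C@H]23)ccc1O | target

Total step count: 12. Longest linear sequence: 12 steps (1 and 2 to 23).

Steps most likely to fail

Step 5. What may go wrong: mismatched double stereodifferentiation, in which the resident C8 centre erodes the catalyst's control of C1; sluggish trapping at the hindered C5, so that acrolein polymerises before it is captured; or trapping on the wrong face of the enolate. The fallback sets out from 8 and separates the two bond formations. The same copper-catalysed vinyl addition is quenched with TMSCl to give silyl enol ether F1, which can be purified and freed of the minor C1 epimer. F1 is then joined to 10 by a Mukaiyama aldol addition (BF3·OEt2, CH2Cl2, −78 °C), whose open transition state should bring the Lewis-acid-bound aldehyde in anti to the pseudo-axial vinyl group. This gives 12, where the fallback comes back to the route (the acidic methanol treatment then gives 13).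

Step 9. What may go wrong: enolisation at C5, β-hydride reduction of the enone by the secondary alkyl nucleophile, or retro-aldol opening of ring A through the C6 alkoxide, in place of 1,2-addition. The fallback sets out from 16 and uses an sp2 nucleophile that has no β-hydrogen: 2-propenylmagnesium bromide with CeCl3 should add to the same α face to give isopropenyl carbinol F2. Chemoselective hydrogenation of its exposed 1,1-disubstituted alkene (H2, RhCl(PPh3)3, benzene), which is far more accessible than the ring B alkene wedged between two fully substituted carbons, then gives 18, where the fallback comes back to the route.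

Step 6. What may go wrong: isomerisation of the secondary allylic alcohol to an ethyl ketone by ruthenium hydride species, dehydration or retro-aldol cleavage of the doubly β-hydroxylated ketone on warming, or oligomerisation outrunning closure of the trans-fused ring. The fallback sets out from 13 and removes the sensitive ketone before ring closure, so that steps 7 and 6 change places. NaBH4 reduction gives monocyclic triol F3, which no longer has a β-hydroxy ketone. Ring-closing metathesis of F3 with the phosphine-free second-generation Hoveyda–Grubbs catalyst RuCl2(H2IMes)(=CH-C6H4-2-OiPr) and 1,4-benzoquinone as hydride scavenger gives 15 directly, where the fallback comes back to the route.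

Further compounds
F1 | step 5 | (3S,6R)-3-ethenyl-3,6-dimethyl-1,6-bis(trimethylsilyloxy)cyclohept-1-ene | C[Si](C)(C)OC1=C[C@](C)(C=C)CC[C@@](C)(O[Si](C)(C)C)C1
F2 | step 9 | (1S,4S,5S,8R)-1,8-dimethyl-4-(prop-1-en-2-yl)bicyclo[5.3.0]dec-2-ene-4,6,8-triol (route locants; C6 epimers) | OC1C[C@](C)(O)CC[C@@]2(C)C=C[C@@](O)(C(C)=C)[C@H]12
F3 | step 6 | (2S,3S,6R)-3-ethenyl-2-(1-hydroxyprop-2-en-1-yl)-3,6-dimethylcycloheptane-1,6-diol (C1 and side-chain carbinol epimers) | OC1C[C@](C)(O)CC[C@@](C)(C=C)[C@@H]1C(O)C=C
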